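**Plan**
1. The side chains are cut first: the C(=O)–CH=CH bond of the hydroxy-enone (alkenyl addition to a ring aldehyde), the ArCH2–CH= and CH3–C(=) bonds of the trisubstituted alkene (carboalumination/benzylation of an alkyne) and the CH(OH)–CH2C≡ bond at the future chain ketone (propargylation).
2. The cyclopentane that remains has two adjacent quaternary carbons whose methyl groups are cis. These two methyl carbons are read as the scar of a CH2–S–CH2 bridge, so the core is a desulfurised cis-fused 3-thiabicyclo[3.3.0]octane.
3. In that bicycle the bond between the two quaternary ring-fusion carbons and the CH2–CH2 bond on the far side of the cyclopentane are cut together. This is a [3+2] between a cyclopropane C–C σ-bond (a 1-vinylcyclopropane, whose vinyl group is the later CH2–C=O arm) and a sulfide-tethered 2-substituted acrylate (whose ester is the later enone carbonyl).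
4. Forward: the sulfide is assembled, the rhodium [3+2] closes thiolane and cyclopentane at once, the vinyl group becomes CH2CH2OH, Raney Ni frees both methyls, the left chain is built (propargylation, methyl/benzyl transfer), then the right chain (ester to aldehyde, alkenylchromium addition, oxidation), and the phenol is released last.
5. Stereochemistry: the cis relation of the quaternary centres comes from the ring fusion and their absolute configuration from the chiral bisphosphine on rhodium (choice between two enantiotopic cyclopropane bonds). The E alkenes come from syn-carboalumination and from a stereodefined alkenylboronate. Carbinol centres made on the way are oxidised to ketones.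

Key step: step 5

Assumption: the drawn configuration is taken as absolute ((1R,2R) at the ring); the sense of induction of the bisphosphine in step 5 cannot be predicted with certainty, so the ligand antipode that gives (1S,5S)-8 is to be used ((R)-H8-BINAP is written).
Abbreviation: Ar = 5-[(tert-butyldimethylsilyl)oxy]-2-methoxy-3-methylphenyl.

**Route**

Step 1
Reactants: 1 2-ethenyl-2-methyloxirane (isoprene monoxide, racemic)
Product: 2 2-methylidenebut-3-en-1-ol
Conditions: LiN(i-Pr)2 (1.2 equiv), Et2O, 0 °C to rt; then H2O
Reagents that add atoms: none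
Why: Base-promoted isomerisation of an epoxide to an allylic alcohol (a methyl proton is removed and the tertiary C–O bond opens), which should give the 2-(hydroxymethyl)-1,3-diene; the stereocentre of 1 is lost.

Step 2
Reactants: 2 2-methylidenebut-3-en-1-ol
Product: 3 (1-ethenylcyclopropyl)methanol
Conditions: Et2Zn (2.0 equiv), CH2I2 (2.0 equiv), CH2Cl2, −10 to 0 °C; then H2O
Reagents that add atoms: diiodomethane, ICI
Why: Hydroxyl-directed Simmons–Smith cyclopropanation in the Furukawa variant, in which the zinc alkoxide should deliver the methylene to the neighbouring 1,1-disubstituted (allylic, more electron-rich) double bond and leave the monosubstituted, homoallylic vinyl group.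

Step 3
Reactants: 3 (1-ethenylcyclopropyl)methanol
Product: 4 S-[(1-ethenylcyclopropyl)methyl] ethanethioate
Conditions: PPh3, i-PrO2C–N=N–CO2i-Pr, AcSH, THF, 0 °C
Reagents that add atoms: thioacetic acid, CC(=O)S
Why: Mitsunobu thioesterification, an SN2 displacement of the alkoxyphosphonium ion by thioacetate at a primary carbon, which at 0 °C should be faster than cyclopropylcarbinyl ionisation and ring expansion.

Step 4
Reactants: 4 S-[(1-ethenylcyclopropyl)methyl] ethanethioate; 5 methyl 2-(bromomethyl)prop-2-enoate
Product: 7 methyl 2-({[(1-ethenylcyclopropyl)methyl]sulfanyl}methyl)prop-2-enoate, via potassium thiolate 6 (not isolated)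
Conditions: K2CO3, MeOH (degassed), 0 °C; then added to 5, 0 °C to rt
Reagents that add atoms: none
Why: Methanolysis of the thioacetate and S-alkylation of the thiolate by the allylic bromide (SN2 and SN2′ attack give the same sulfide), which installs the CH2–S–CH2 tether between the vinylcyclopropane and the acrylate.

Step 5
Reactants: 7 methyl 2-({[(1-ethenylcyclopropyl)methyl]sulfanyl}methyl)prop-2-enoate
Product: 8 methyl (1S,5S)-5-ethenyl-3-thiabicyclo[3.3.0]octane-1-carboxylate (cis-fused; ester and vinyl on the two ring-fusion carbons)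
Conditions: [Rh(CO)2Cl]2 (5 mol%), (R)-H8-BINAP (12 mol%), AgSbF6 (12 mol%), ClCH2CH2Cl, 80 °C
Reagents that add atoms: none
Why: Cationic monovalent rhodium should coordinate the vinyl group of 7 and insert into one of the two enantiotopic cyclopropane bonds at the quaternary carbon (release of about 27 kcal/mol of ring strain) to give a σ-alkyl/π-allyl rhodacycle; the tethered acrylate C=C then inserts into the rhodium–allyl bond at the quaternary terminus in a 5-exo sense, which closes the thiolane and joins the two future quaternary carbons, and C(sp3)–C(sp3) reductive elimination from the six-membered rhodacycle closes the cyclopentane through the CH2–CH2 bond. The closest known reaction type is the rhodium-catalysed intramolecular [3+2] cycloaddition of 1-ene- and 1-yne-vinylcyclopropanes, which is enantioselective with axially chiral bisphosphines in the yne series. Both new stereocentres are the ring-fusion carbons: their cis relation is enforced by the three-atom CH2–S–CH2 tether, because a trans-fused bicyclo[3.3.0]octane is strongly disfavoured, and their absolute configuration is set by the ligand in the insertion step. The step needs cycloaddition to win over β-hydride elimination of the ring-opened alkylrhodium (acyclic dienes); the electron-poor acrylate should insert fast, the inserted carbon is quaternary and offers no β-hydrogen, and attachment of the tether at the vinyl-bearing cyclopropane carbon excludes a [5+2] mode. The thioether and the ester should bind rhodium only reversibly, and the vinyl group that activates the cyclopropane survives as the handle for the CH2–C=O arm.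

Step 6
Reactants: 8 methyl (1S,5S)-5-ethenyl-3-thiabicyclo[3.3.0]octane-1-carboxylate
Product: 10 methyl (1S,5S)-5-(2-hydroxyethyl)-3-thiabicyclo[3.3.0]octane-1-carboxylate, via alkylborane 9 (not isolated)
Conditions: 9-BBN, THF, 0 °C to rt; then NaOH, H2O2, H2O, 0 °C
Reagents that add atoms: hydrogen peroxide, OO
Why: Anti-Markovnikov hydroboration–oxidation of the vinyl group on the quaternary carbon; cold basic peroxide is slow towards the dialkyl sulfide and the neopentyl ester, and any sulfoxide formed would be desulfurised in step 7 all the same.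

Step 7
Reactants: 10 methyl (1S,5S)-5-(2-hydroxyethyl)-3-thiabicyclo[3.3.0]octane-1-carboxylate
Product: 11 methyl (1R,2R)-2-(2-hydroxyethyl)-1,2-dimethylcyclopentane-1-carboxylate (methyl groups cis)
Conditions: Raney Ni (W-2, excess), EtOH/THF, rt
Reagents that add atoms: none
Why: Raney nickel desulfurisation (Mozingo reduction) hydrogenolyses both C–S bonds, so the temporary CH2–S–CH2 bridge becomes the two cis methyl groups; no stereocentre is touched and the descriptors change only because sulfur leaves the priority ranking.

Step 8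
Reactants: 11 methyl (1R,2R)-2-(2-hydroxyethyl)-1,2-dimethylcyclopentane-1-carboxylate
Product: 12 methyl (1R,2R)-1,2-dimethyl-2-(2-oxoethyl)cyclopentane-1-carboxylate
Conditions: Dess–Martin periodinane, NaHCO3, CH2Cl2, 0 °C to rt (11 used without storage)
Reagents that add atoms: none
Why: Dess–Martin oxidation of the primary alcohol to the aldehyde under buffered conditions; prompt oxidation forestalls lactonisation of the δ-hydroxy ester.

Step 9
Reactants: 12 methyl (1R,2R)-1,2-dimethyl-2-(2-oxoethyl)cyclopentane-1-carboxylate
Product: 13 methyl (1R,2R)-2-(2-hydroxypent-4-yn-1-yl)-1,2-dimethylcyclopentane-1-carboxylate (both carbinol epimers)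
Conditions: HC≡CCH2Br, Zn dust, THF, 0 °C; then H2O
Reagents that add atoms: 3-bromoprop-1-yne, C#CCBr
Why: Barbier propargylation, in which allenylzinc bromide adds through an SE2′ transition state to the unhindered aldehyde and not to the neopentyl ester; the new carbinol centre is uncontrolled, which does not matter because it becomes the chain ketone in step 16.

Step 10
Reactants: 14 1-bromo-2-methoxy-3-methylbenzene
Product: 16 3-bromo-4-methoxy-5-methylphenol, via arylboronate 15 (not isolated)
Conditions: [Ir(OMe)(cod)]2 (1.5 mol%), 4,4′-di-tert-butyl-2,2′-bipyridine (3 mol%), B2pin2 (0.6 equiv), THF, 80 °C; then NaOH, H2O2, 0 °C to rt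
Reagents that add atoms: hydrogen peroxide, OO
Why: Sterically controlled iridium-catalysed aromatic C–H borylation should go to the only ring C–H without an ortho substituent (para to the methoxy group), and oxidation of the C–B bond in the same flask gives the phenol.

Step 11
Reactants: 16 3-bromo-4-methoxy-5-methylphenol
Product: 17 (3-bromo-4-methoxy-5-methylphenoxy)(tert-butyl)dimethylsilane
Conditions: TBSCl, imidazole, DMF, rt
Reagents that add atoms: tert-butyl(chloro)dimethylsilane, CC(C)(C)[Si](C)(C)Cl
Why: Silylation of the phenol; the silyl ether masks the oxidation-prone hydroquinone monoether through the organometallic and oxidation steps and comes off last under mild fluoride conditions.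

Step 12
Reactants: 17 (3-bromo-4-methoxy-5-methylphenoxy)(tert-butyl)dimethylsilane
Product: 19 {5-[(tert-butyldimethylsilyl)oxy]-2-methoxy-3-methylphenyl}methanol, via aryllithium 18 (not isolated)
Conditions: n-BuLi, THF, −78 °C; then (CH2O)n, −78 °C to rt; then H2O
Reagents that add atoms: formaldehyde (as paraformaldehyde), C=O
Why: Bromine–lithium exchange to an aryllithium stabilised by the ortho methoxy group, followed by hydroxymethylation with formaldehyde.

Step 13
Reactants: 19 {5-[(tert-butyldimethylsilyl)oxy]-2-methoxy-3-methylphenyl}methanol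
Product: 20 tert-butyl[3-(chloromethyl)-4-methoxy-5-methylphenoxy]dimethylsilane
Conditions: PPh3, CCl4, CH2Cl2, rt
Reagents that add atoms: tetrachloromethane, ClC(Cl)(Cl)Cl
Why: Appel chlorination turns the benzylic alcohol into the chloride under neutral conditions that keep the silyl ether.

Step 14
Reactants: 13 methyl (1R,2R)-2-(2-hydroxypent-4-yn-1-yl)-1,2-dimethylcyclopentane-1-carboxylate; 20 tert-butyl[3-(chloromethyl)-4-methoxy-5-methylphenoxy]dimethylsilane
Product: 22 methyl (1R,2R)-2-[(4E)-6-Ar-2-hydroxy-4-methylhex-4-en-1-yl]-1,2-dimethylcyclopentane-1-carboxylate (both carbinol epimers), via alkenylalane 21 (not isolated)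
Conditions: AlMe3 (3.5 equiv), Cp2ZrCl2 (0.3 equiv), ClCH2CH2Cl, 0 °C to rt; volatiles removed; then 20, Pd(PPh3)4 (5 mol%), THF, rt; then H2O
Reagents that add atoms: trimethylaluminium, C[Al](C)C
Why: Zirconium-catalysed carboalumination (Negishi) adds CH3 and Al syn across the terminal alkyne with CH3 on the internal carbon, and palladium-catalysed coupling of the alkenylalane with the benzylic chloride replaces Al with retention, which sets the E trisubstituted double bond; the hydroxyl travels as its aluminium alkoxide and the neopentyl ester should be left alone.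

Step 15
Reactants: 22 methyl (1R,2R)-2-[(4E)-6-Ar-2-hydroxy-4-methylhex-4-en-1-yl]-1,2-dimethylcyclopentane-1-carboxylate
Product: 23 (4E)-6-Ar-1-[(1R,2R)-2-(hydroxymethyl)-1,2-dimethylcyclopentyl]-4-methylhex-4-en-2-ol (both carbinol epimers)
Conditions: i-Bu2AlH (4 equiv), CH2Cl2, −78 to 0 °C; aq potassium sodium tartrate
Reagents that add atoms: none
Why: Aluminium hydride reduction of the hindered methyl ester to the neopentyl primary alcohol; the alkene and the aryl silyl ether are inert.

Step 16
Reactants: 23 (4E)-6-Ar-1-[(1R,2R)-2-(hydroxymethyl)-1,2-dimethylcyclopentyl]-4-methylhex-4-en-2-ol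
Product: 24 (1R,2R)-2-[(4E)-6-Ar-4-methyl-2-oxohex-4-en-1-yl]-1,2-dimethylcyclopentane-1-carbaldehyde
Conditions: Dess–Martin periodinane (3 equiv), NaHCO3, CH2Cl2, 0 °C
Reagents that add atoms: none
Why: Double Dess–Martin oxidation gives the chain ketone and the ring aldehyde in one operation; the buffered, non-basic medium should keep the β,γ-double bond out of conjugation.

Step 17
Reactants: 25 (3E)-2-methyl-4-(4,4,5,5-tetramethyl-1,3,2-dioxaborolan-2-yl)but-3-en-2-ol
Product: 26 (3E)-4-iodo-2-methylbut-3-en-2-ol
Conditions: NaOH (aq), I2, THF, 0 °C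
Reagents that add atoms: iodine, [I][I]
Why: Iododeboronation of an alkenylboronate under basic conditions, which proceeds with retention and should give the E alkenyl iodide.

Step 18
Reactants: 24 (1R,2R)-2-[(4E)-6-Ar-4-methyl-2-oxohex-4-en-1-yl]-1,2-dimethylcyclopentane-1-carbaldehyde; 26 (3E)-4-iodo-2-methylbut-3-en-2-ol
Product: 28 (4E)-6-Ar-1-[(1R,2R)-2-[(2E)-1,4-dihydroxy-4-methylpent-2-en-1-yl]-1,2-dimethylcyclopentyl]-4-methylhex-4-en-2-one (both epimers at the new carbinol), via alkenylchromium 27 (not isolated)
Conditions: CrCl2 (6 equiv), NiCl2 (2 mol%), DMF, rt; then H2O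
Reagents that add atoms: none
Why: Nozaki–Hiyama–Kishi reaction, in which zerovalent nickel inserts into the C–I bond with retention and hands the alkenyl group to trivalent chromium, and the alkenylchromium adds to the aldehyde only, so the ketone, the free tertiary alcohol and the β,γ-alkene are tolerated; the new carbinol centre is uncontrolled and is oxidised in step 19.

Step 19
Reactants: 28 (4E)-6-Ar-1-[(1R,2R)-2-[(2E)-1,4-dihydroxy-4-methylpent-2-en-1-yl]-1,2-dimethylcyclopentyl]-4-methylhex-4-en-2-one
Product: 29 (2E)-1-[(1R,2R)-2-[(4E)-6-Ar-4-methyl-2-oxohex-4-en-1-yl]-1,2-dimethylcyclopentyl]-4-hydroxy-4-methylpent-2-en-1-one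
Conditions: Dess–Martin periodinane, NaHCO3, CH2Cl2, 0 °C
Reagents that add atoms: none
Why: Dess–Martin oxidation of the secondary allylic alcohol to the E enone; the tertiary alcohol cannot be oxidised.

Step 20
Reactants: 29 (2E)-1-[(1R,2R)-2-[(4E)-6-Ar-4-methyl-2-oxohex-4-en-1-yl]-1,2-dimethylcyclopentyl]-4-hydroxy-4-methylpent-2-en-1-one
Product: 30 (2E)-4-hydroxy-1-[(1R,2R)-2-[(4E)-6-(5-hydroxy-2-methoxy-3-methylphenyl)-4-methyl-2-oxohex-4-en-1-yl]-1,2-dimethylcyclopentyl]-4-methylpent-2-en-1-one
Conditions: KHF2, MeOH, rt
Reagents that add atoms: none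
Why: Fluoride cleavage of the phenolic silyl ether, selective for aryl silyl ethers and close to neutral, so that the β,γ-unsaturated ketone should not isomerise and the γ-hydroxy enone should not fragment.

**Compound list**
1 | 2-ethenyl-2-methyloxirane (racemic) | CC1(C=C)CO1 | starting material
2 | 2-methylidenebut-3-en-1-ol | OCC(=C)C=C | intermediate
3 | (1-ethenylcyclopropyl)methanol | OCC1(C=C)CC1 | intermediate
4 | S-[(1-ethenylcyclopropyl)methyl] ethanethioate | CC(=O)SCC1(C=C)CC1 | intermediate
5 | methyl 2-(bromomethyl)prop-2-enoate | COC(=O)C(=C)CBr | starting material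
6 | potassium (1-ethenylcyclopropyl)methanethiolate (not isolated) | [K+].[S-]CC1(C=C)CC1 | intermediate
7 | methyl 2-({[(1-ethenylcyclopropyl)methyl]sulfanyl}methyl)prop-2-enoate | COC(=O)C(=C)CSCC1(C=C)CC1 | intermediate
8 | methyl (1S,5S)-5-ethenyl-3-thiabicyclo[3.3.0]octane-1-carboxylate | C=C[C@@]12CCC[C@@]1(CSC2)C(=O)OC | intermediate
9 | methyl (1S,5R)-5-[2-(9-borabicyclo[3.3.1]nonan-9-yl)ethyl]-3-thiabicyclo[3.3.0]octane-1-carboxylate (not isolated) | B1(CC[C@@]23CCC[C@@]2(CSC3)C(=O)OC)C2CCCC1CCC2 | intermediate
10 | methyl (1S,5S)-5-(2-hydroxyethyl)-3-thiabicyclo[3.3.0]octane-1-carboxylate | OCC[C@@]12CCC[C@@]1(CSC2)C(=O)OC | intermediate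
11 | methyl (1R,2R)-2-(2-hydroxyethyl)-1,2-dimethylcyclopentane-1-carboxylate | OCC[C@@]1(C)CCC[C@@]1(C)C(=O)OC | intermediate
12 | methyl (1R,2R)-1,2-dimethyl-2-(2-oxoethyl)cyclopentane-1-carboxylate | O=CC[C@@]1(C)CCC[C@@]1(C)C(=O)OC | intermediate
13 | methyl (1R,2R)-2-(2-hydroxypent-4-yn-1-yl)-1,2-dimethylcyclopentane-1-carboxylate (both carbinol epimers) | C#CCC(O)C[C@@]1(C)CCC[C@@]1(C)C(=O)OC | intermediate
14 | 1-bromo-2-methoxy-3-methylbenzene | COc1c(C)cccc1Br | starting material
15 | 2-(3-bromo-4-methoxy-5-methylphenyl)-4,4,5,5-tetramethyl-1,3,2-dioxaborolane (not isolated) | COc1c(C)cc(cc1Br)B1OC(C)(C)C(C)(C)O1 | intermediate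
16 | 3-bromo-4-methoxy-5-methylphenol | COc1c(C)cc(O)cc1Br | intermediate
17 | (3-bromo-4-methoxy-5-methylphenoxy)(tert-butyl)dimethylsilane | COc1c(C)cc(O[Si](C)(C)C(C)(C)C)cc1Br | intermediate
18 | {5-[(tert-butyldimethylsilyl)oxy]-2-methoxy-3-methylphenyl}lithium (not isolated) | COc1c(C)cc(O[Si](C)(C)C(C)(C)C)cc1[Li] | intermediate
19 | {5-[(tert-butyldimethylsilyl)oxy]-2-methoxy-3-methylphenyl}methanol | COc1c(C)cc(O[Si](C)(C)C(C)(C)C)cc1CO | intermediate
20 | tert-butyl[3-(chloromethyl)-4-methoxy-5-methylphenoxy]dimethylsilane | COc1c(C)cc(O[Si](C)(C)C(C)(C)C)cc1CCl | intermediate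
21 | methyl (1R,2R)-2-[(4E)-5-(dimethylalumanyl)-2-[(dimethylalumanyl)oxy]-4-methylpent-4-en-1-yl]-1,2-dimethylcyclopentane-1-carboxylate (not isolated) | C[Al](C)/C=C(\C)CC(O[Al](C)C)C[C@@]1(C)CCC[C@@]1(C)C(=O)OC | intermediate
22 | methyl (1R,2R)-2-[(4E)-6-Ar-2-hydroxy-4-methylhex-4-en-1-yl]-1,2-dimethylcyclopentane-1-carboxylate (both carbinol epimers) | COc1c(C)cc(O[Si](C)(C)C(C)(C)C)cc1C/C=C(\C)CC(O)C[C@@]1(C)CCC[C@@]1(C)C(=O)OC | intermediate
23 | (4E)-6-Ar-1-[(1R,2R)-2-(hydroxymethyl)-1,2-dimethylcyclopentyl]-4-methylhex-4-en-2-ol (both carbinol epimers) | COc1c(C)cc(O[Si](C)(C)C(C)(C)C)cc1C/C=C(\C)CC(O)C[C@@]1(C)CCC[C@@]1(C)CO | intermediate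
24 | (1R,2R)-2-[(4E)-6-Ar-4-methyl-2-oxohex-4-en-1-yl]-1,2-dimethylcyclopentane-1-carbaldehyde | COc1c(C)cc(O[Si](C)(C)C(C)(C)C)cc1C/C=C(\C)CC(=O)C[C@@]1(C)CCC[C@@]1(C)C=O | intermediate
25 | (3E)-2-methyl-4-(4,4,5,5-tetramethyl-1,3,2-dioxaborolan-2-yl)but-3-en-2-ol | CC(C)(O)/C=C/B1OC(C)(C)C(C)(C)O1 | starting material
26 | (3E)-4-iodo-2-methylbut-3-en-2-ol | CC(C)(O)/C=C/I | intermediate
27 | dichloro[(1E)-3-hydroxy-3-methylbut-1-en-1-yl]chromium (not isolated) | CC(C)(O)/C=C/[Cr](Cl)Cl | intermediate
28 | (4E)-6-Ar-1-[(1R,2R)-2-[(2E)-1,4-dihydroxy-4-methylpent-2-en-1-yl]-1,2-dimethylcyclopentyl]-4-methylhex-4-en-2-one (both epimers at the new carbinol) | COc1c(C)cc(O[Si](C)(C)C(C)(C)C)cc1C/C=C(\C)CC(=O)C[C@@]1(C)CCC[C@@]1(C)C(O)/C=C/C(C)(C)O | intermediate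
29 | (2E)-1-[(1R,2R)-2-[(4E)-6-Ar-4-methyl-2-oxohex-4-en-1-yl]-1,2-dimethylcyclopentyl]-4-hydroxy-4-methylpent-2-en-1-one | COc1c(C)cc(O[Si](C)(C)C(C)(C)C)cc1C/C=C(\C)CC(=O)C[C@@]1(C)CCC[C@@]1(C)C(=O)/C=C/C(C)(C)O | intermediate
30 | (2E)-4-hydroxy-1-[(1R,2R)-2-[(4E)-6-(5-hydroxy-2-methoxy-3-methylphenyl)-4-methyl-2-oxohex-4-en-1-yl]-1,2-dimethylcyclopentyl]-4-methylpent-2-en-1-one | COc1c(C)cc(O)cc1C/C=C(\C)CC(=O)C[C@@]1(C)CCC[C@@]1(C)C(=O)/C=C/C(C)(C)O | target

**Count**
Total step count: 20. Longest linear sequence: 15 steps (steps 1–9, 14–16, 18–20).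

**Steps most likely to fail**

Step 5. The thioether may hold the rhodium catalyst, or rhodium may insert into the allylic C–S bond. Insertion of the hindered 1,1-disubstituted acrylate may be slower than β-hydride elimination of the ring-opened alkylrhodium, which would give acyclic dienes. The ligand may also discriminate the two enantiotopic cyclopropane bonds poorly. The fallback sets out from 4 and comes back at 11; it makes the same two ring bonds by a thiyl-radical-mediated intermolecular vinylcyclopropane/alkene [3+2] annulation. Thioacetate 4 is heated with methyl methacrylate (5 equiv), PhSSPh (20 mol%) and AIBN in benzene at 80 °C. PhS• adds to the vinyl terminus, the cyclopropylcarbinyl radical opens, the primary radical adds to the methacrylate, and the tertiary ester radical closes 5-exo on the allyl sulfide with loss of PhS•. This should give methyl 2-[(acetylsulfanyl)methyl]-2-ethenyl-1-methylcyclopentane-1-carboxylate F1 as a racemic mixture of cis and trans isomers. Hydroboration with 9-BBN and oxidation with Me3NO should give methyl 2-[(acetylsulfanyl)methyl]-2-(2-hydroxyethyl)-1-methylcyclopentane-1-carboxylate F2, and Raney Ni then turns CH2SAc into CH3. The cis-dimethyl isomer is separated and resolved on a chiral stationary phase to give 11. The price is the loss of the relative and absolute control that the tether and the ligand provide.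

Step 14. Residual AlMe3 may transfer methyl to palladium (ethylarene from 20), transmetalation of the alkoxide-bound alkenylalane may be slow, and the alane may be lost by protonolysis. The fallback sets out from 13 and 20 and comes back at 22; the roles of nucleophile and electrophile are exchanged and the coupling is run as a separate step. The carboalumination mixture from 13 is quenched with I2 (THF, −30 °C) to give, with retention, methyl (1R,2R)-2-[(4E)-2-hydroxy-5-iodo-4-methylpent-4-en-1-yl]-1,2-dimethylcyclopentane-1-carboxylate F3. Chloride 20 is converted with Zn dust and LiCl in THF into ({5-[(tert-butyldimethylsilyl)oxy]-2-methoxy-3-methylphenyl}methyl)zinc chloride F4. Negishi coupling of F3 with F4 (Pd(PPh3)4, THF, rt) should give 22.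

Step 18. Addition to the aldehyde, which sits on a quaternary carbon next to a second one, may be so slow that aldol cyclisation between the chain ketone and the aldehyde, or reduction of the aldehyde by divalent chromium, takes over. The fallback sets out from 24 and comes back at 29; the aldehyde carbon is used as an acyl electrophile instead. Pinnick oxidation (NaClO2, NaH2PO4, 2-methylbut-2-ene, t-BuOH/H2O) should give (1R,2R)-2-[(4E)-6-Ar-4-methyl-2-oxohex-4-en-1-yl]-1,2-dimethylcyclopentane-1-carboxylic acid F5. 1-Chloro-N,N,2-trimethylprop-1-en-1-amine in CH2Cl2 converts it, without acid, into (1R,2R)-2-[(4E)-6-Ar-4-methyl-2-oxohex-4-en-1-yl]-1,2-dimethylcyclopentane-1-carbonyl chloride F6. Palladium-catalysed acylative Suzuki–Miyaura coupling of F6 with alkenylboronate 25 (Pd(PPh3)4, anhydrous K3PO4, toluene, 60 °C) should give enone 29 directly, so that steps 17 to 19 are not needed.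

**Further compounds**
F1 | step 5 | methyl 2-[(acetylsulfanyl)methyl]-2-ethenyl-1-methylcyclopentane-1-carboxylate (racemic, cis and trans) | COC(=O)C1(C)CCCC1(C=C)CSC(C)=O
F2 | step 5 | methyl 2-[(acetylsulfanyl)methyl]-2-(2-hydroxyethyl)-1-methylcyclopentane-1-carboxylate (racemic, cis and trans) | COC(=O)C1(C)CCCC1(CCO)CSC(C)=O
F3 | step 14 | methyl (1R,2R)-2-[(4E)-2-hydroxy-5-iodo-4-methylpent-4-en-1-yl]-1,2-dimethylcyclopentane-1-carboxylate | I/C=C(\C)CC(O)C[C@@]1(C)CCC[C@@]1(C)C(=O)OC
F4 | step 14 | ({5-[(tert-butyldimethylsilyl)oxy]-2-methoxy-3-methylphenyl}methyl)zinc chloride | COc1c(C)cc(O[Si](C)(C)C(C)(C)C)cc1C[Zn]Cl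
F5 | step 18 | (1R,2R)-2-[(4E)-6-Ar-4-methyl-2-oxohex-4-en-1-yl]-1,2-dimethylcyclopentane-1-carboxylic acid | COc1c(C)cc(O[Si](C)(C)C(C)(C)C)cc1C/C=C(\C)CC(=O)C[C@@]1(C)CCC[C@@]1(C)C(O)=O
F6 | step 18 | (1R,2R)-2-[(4E)-6-Ar-4-methyl-2-oxohex-4-en-1-yl]-1,2-dimethylcyclopentane-1-carbonyl chloride | COc1c(C)cc(O[Si](C)(C)C(C)(C)C)cc1C/C=C(\C)CC(=O)C[C@@]1(C)CCC[C@@]1(C)C(Cl)=O
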